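**Retrosynthetic overview**

1. The target gibberellin comes from its 15-deoxy congener 23 by allylic oxidation at C-15, then oxidation and 1,2-reduction to invert C-15. Compound 23 comes from the 3,6-diketone 17 by one-carbon homologation of the C-6 ketone (C-7) and axial-selective reduction at C-3.
2. Key disconnection: the C-5/C-10 and C-2/C-3 bonds, both made in one base-mediated aldol/lactonisation/Dieckmann cascade of a 1,4-diketone whose two arms sit on C-8 and C-9 of a preformed C/D bicycle.
3. Feature used: the C-6 ketone hangs on quaternary C-8 and can enolise only towards C-5. The C-10 ketone takes up C-5 (ring B) and its oxygen captures one ester of the prochiral methylmalonate carbon C-4 as the 19,10-lactone. The other ester becomes C-3 and is attacked by C-2 (ring A), which is activated by an ester that is removed later.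
4. The diketone comes from a cyclohexane made by catalytic asymmetric Diels–Alder reaction (ring C, C-8/C-9), enolate propargylation (quaternary C-8) and ketyl–alkyne cyclisation (ring D, 13-OH, 16,17-alkene).
5. Ring order: C, D, then B, lactone and A in the key step.

Key step: step 10

Remark: gibberellin numbering is used for all intermediates, α and β follow gibberellin usage (the 19,10-lactone lies on the α face), C-7 is carried as the free acid from step 13 on, and the configuration at C-9 set in step 1 is assumed to survive the later steps in which C-9 is alpha to a carbonyl.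

Step 1
Reactants: 1 2-(trimethylsilyloxy)buta-1,3-diene; 2 ethyl (E)-4-oxobut-2-enoate
Product: 3 ethyl (1R,6R)-6-formyl-3-(trimethylsilyloxy)cyclohex-3-ene-1-carboxylate
Conditions: (S)-3,3-diphenyl-1-(o-tolyl)tetrahydro-1H,3H-pyrrolo[1,2-c][1,3,2]oxazaborole protonated with HNTf2 (10 mol%), CH2Cl2, −78 °C
Reagents that add atoms: none
Why: Lewis-acid-catalysed Diels–Alder reaction in which the cationic oxazaborolidine binds the formyl group of 2, so that the formyl-bearing carbon (C-9) ends para and the ester-bearing carbon (C-8) meta to the siloxy carbon (C-13), the (E)-dienophile gives the trans adduct, and face shielding by the catalyst should set C-9 absolutely.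

Step 2
Reactants: 3 ethyl (1R,6R)-6-formyl-3-(trimethylsilyloxy)cyclohex-3-ene-1-carboxylate
Product: 4 ethyl (7R,8R)-8-(1,3-dioxolan-2-yl)-1,4-dioxaspiro[4.5]decane-7-carboxylate
Conditions: HOCH2CH2OH (5 equiv), TsOH·H2O (5 mol%), benzene, reflux, water separator
Reagents that add atoms: ethane-1,2-diol OCCO
Why: Acid-catalysed acetalisation turns the silyl enol ether into the ketone dioxolane and the aldehyde into its dioxolane, so that the ester alpha-hydrogen at C-8 is the only acidic site left and the two stereocentres are not touched.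

Step 3
Reactants: 4 ethyl (7R,8R)-8-(1,3-dioxolan-2-yl)-1,4-dioxaspiro[4.5]decane-7-carboxylate; 5 3-bromoprop-1-yne
Product: 6 ethyl (7S,8R)-8-(1,3-dioxolan-2-yl)-7-(prop-2-yn-1-yl)-1,4-dioxaspiro[4.5]decane-7-carboxylate
Conditions: LiN(i-Pr)2, THF, −78 °C; then 5, DMPU, −78 → −20 °C
Reagents that add atoms: none
Why: Ester enolate alkylation in which the planar C-8 enolate is attacked anti to the neighbouring dioxolanyl group, so that the propargyl carbon (C-15) is trans and the ester carbon (C-6) cis to C-10, which sets the quaternary centre C-8.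

Step 4
Reactants: 6 ethyl (7S,8R)-8-(1,3-dioxolan-2-yl)-7-(prop-2-yn-1-yl)-1,4-dioxaspiro[4.5]decane-7-carboxylate
Product: 7 ethyl (1S,2R)-2-(1,3-dioxolan-2-yl)-5-oxo-1-(prop-2-yn-1-yl)cyclohexane-1-carboxylate
Conditions: pyridinium p-toluenesulfonate (20 mol%), acetone–H2O (10:1), 23 °C
Reagents that add atoms: water O
Why: Chemoselective acetal hydrolysis, because the ketone ketal ionises much faster than the hindered aldehyde acetal, so that mild acid frees only the C-13 ketone.

Step 5
Reactants: 7 ethyl (1S,2R)-2-(1,3-dioxolan-2-yl)-5-oxo-1-(prop-2-yn-1-yl)cyclohexane-1-carboxylate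
Product: 8 ethyl 2-(1,3-dioxolan-2-yl)-5-hydroxy-6-methylenebicyclo[3.2.1]octane-1-carboxylate (dioxolanyl on C-2 trans to the two-carbon bridge)
Conditions: SmI2 (2.5 equiv), HMPA, t-BuOH (2 equiv), THF, 0 → 23 °C
Reagents that add atoms: none
Why: Ketyl–alkyne reductive cyclisation in which the C-13 ketyl adds 5-exo-dig to the axial propargyl group and gives the bicyclo[3.2.1]octane with the bridgehead 13-OH and the exocyclic 16,17-alkene, the bridge geometry fixing C-13.

Step 6
Reactants: 8 ethyl 2-(1,3-dioxolan-2-yl)-5-hydroxy-6-methylenebicyclo[3.2.1]octane-1-carboxylate; 9 chloroiodomethane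
Product: 10 2-chloro-1-[2-(1,3-dioxolan-2-yl)-5-hydroxy-6-methylenebicyclo[3.2.1]octan-1-yl]ethan-1-one
Conditions: 9 (3 equiv), MeLi·LiBr (3 equiv, slow addition), THF–Et2O, −78 °C; then aq. NH4Cl
Reagents that add atoms: none
Why: Chloromethyllithium, made in the flask by iodine–lithium exchange, adds once to the ester and the tetrahedral adduct holds at −78 °C and collapses on work-up to the alpha-chloro ketone, which brings in C-5 (ester to chloromethyl ketone homologation).

Step 7
Reactants: 10 2-chloro-1-[2-(1,3-dioxolan-2-yl)-5-hydroxy-6-methylenebicyclo[3.2.1]octan-1-yl]ethan-1-one; 11 dimethyl 2-methylmalonate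
Product: 12 dimethyl 2-{2-[2-(1,3-dioxolan-2-yl)-5-hydroxy-6-methylenebicyclo[3.2.1]octan-1-yl]-2-oxoethyl}-2-methylmalonate
Conditions: 11, NaH, NaI (10 mol%), THF–DMF, 0 → 23 °C
Reagents that add atoms: none
Why: SN2 displacement of the activated primary chloride by the sodium malonate installs C-4 with its methyl group and both ester carbons (C-3 and C-19), and C-4 stays prochiral.

Step 8
Reactants: 12 dimethyl 2-{2-[2-(1,3-dioxolan-2-yl)-5-hydroxy-6-methylenebicyclo[3.2.1]octan-1-yl]-2-oxoethyl}-2-methylmalonate
Product: 13 dimethyl 2-[2-(2-formyl-5-hydroxy-6-methylenebicyclo[3.2.1]octan-1-yl)-2-oxoethyl]-2-methylmalonate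
Conditions: TsOH·H2O (10 mol%), acetone–H2O (20:1), 40 °C
Reagents that add atoms: water O
Why: Acid-catalysed acetal hydrolysis with exchange to acetone frees the C-10 aldehyde under conditions mild enough for the tertiary allylic 13-alcohol.

Step 9
Reactants: 13 dimethyl 2-[2-(2-formyl-5-hydroxy-6-methylenebicyclo[3.2.1]octan-1-yl)-2-oxoethyl]-2-methylmalonate; 14 methyl acrylate
Product: 15 dimethyl 2-{2-[5-hydroxy-2-(4-methoxy-4-oxobutanoyl)-6-methylenebicyclo[3.2.1]octan-1-yl]-2-oxoethyl}-2-methylmalonate
Conditions: 14 (3 equiv), 3-benzyl-5-(2-hydroxyethyl)-4-methylthiazolium chloride (20 mol%), Et3N, 1,4-dioxane, 70 °C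
Reagents that add atoms: none
Why: Stetter reaction in which the carbene-derived acyl anion equivalent of the aldehyde adds 1,4 to methyl acrylate and gives the gamma-keto ester, that is C-10 as a ketone carrying C-1, C-2 and the removable ester carbon on C-2.

Step 10
Reactants: 15 dimethyl 2-{2-[5-hydroxy-2-(4-methoxy-4-oxobutanoyl)-6-methylenebicyclo[3.2.1]octan-1-yl]-2-oxoethyl}-2-methylmalonate
Product: 17 pentacyclic beta-keto ester (rings A to D with the 19,10-lactone; CO2Me on C-2; ketones at C-3 and C-6; 13-OH; 16-ene; C-2 as keto/enol mixture), via aldol lactone 16 (not isolated)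
Conditions: t-BuOK (3.0 equiv), THF, −40 → 23 °C; then AcOH
Reagents that add atoms: none
Why: Base-mediated aldol/lactonisation/Dieckmann cascade, whose first two stages are those of a Stobbe condensation (the closest known reaction type) and whose last stage is a Dieckmann condensation. The C-6 ketone is attached to quaternary C-8 and can enolise only towards C-5; this enolate adds to the C-10 ketone (5-(enolendo)-exo-trig, the mode by which 1,4-diketones close), which forms the C-5/C-10 bond and ring B, the C-10 alkoxide acylates one ester of the prochiral C-4 malonate (5-exo-trig) to give the 19,10-lactone 16, and the methoxide set free makes the C-2 ester enolate, which is acylated by the remaining C-4 ester (6-(enolexo)-exo-trig) and forms the C-2/C-3 bond and ring A. C-10 and C-5 are set under reversible aldol conditions: only adducts with the C-10 oxygen and the C-5 malonyl group cis can lactonise, and of these the one with the C-1 chain on the face of H-9 and the small oxygen next to C-11 should be favoured, after which the lactone bridge allows only the trans A/B fusion. C-4 is set by the ring closure itself, because the two esters exchange by reversible translactonisation and only the ester cis to the C-1/C-2 chain on the lactone ring can be reached by C-2. The step needs the pairing of the C-5 enolate with the C-10 ketone to win over the pairing of the C-1 enolate with the C-6 ketone, and ring closure to win over loss of the lactone carboxylate by beta-elimination: the C-6 carbonyl lies between quaternary C-8 and the neopentyl-type C-5 methylene and is by far the poorer acceptor, so that under reversible aldol conditions the C-10 adduct should dominate and be drained by lactonisation, the C-9 enolate is hindered and has no ring closure open to it, and the elimination from the C-5/C-6 enolate of the cis-fused lactone is the reverse of a 5-endo-trig closure and is held back further by the low temperature and the acid quench. The stabilised beta-keto ester enolate of 17 is the thermodynamic sink that pulls the reversible steps forward.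

Step 11
Reactants: 17 pentacyclic beta-keto ester; 18 (methoxymethyl)triphenylphosphonium chloride
Product: 19 C-6 methoxymethylene derivative of 17 (enol ether at C-6/C-7, E/Z mixture)
Conditions: 18 (6 equiv), KN(SiMe3)2 (5.8 equiv), THF, 0 → 50 °C
Reagents that add atoms: none
Why: Wittig methoxymethylenation in which the excess ylide first turns the beta-keto ester and the 13-OH into their anions, which protects the C-3 carbonyl, and then olefinates the C-6 ketone and brings in C-7.

Step 12
Reactants: 19 C-6 methoxymethylene derivative of 17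
Product: 20 2-methoxycarbonyl-3-oxo lactone 7-aldehyde (6β-CHO)
Conditions: 1 M HCl, THF, 23 °C
Reagents that add atoms: water O
Why: Acid hydrolysis of the enol ether gives the C-7 aldehyde, and the epimerisable C-6 should equilibrate through the enol to the 6β-aldehyde, which is trans to the C-4 substituent on C-5 (thermodynamic control).

Step 13
Reactants: 20 2-methoxycarbonyl-3-oxo lactone 7-aldehyde (6β-CHO)
Product: 21 2-methoxycarbonyl-3-oxo lactone 7-oic acid
Conditions: NaClO2, NaH2PO4, 2-methylbut-2-ene, t-BuOH–H2O, 0 → 23 °C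
Reagents that add atoms: sodium chlorite [Na+].[O-]Cl=O
Why: Pinnick oxidation converts the aldehyde into the acid without touching the alkene, the tertiary alcohol or the beta-keto ester, the scavenger taking up the hypochlorous acid.

Step 14
Reactants: 21 2-methoxycarbonyl-3-oxo lactone 7-oic acid
Product: 22 3-oxo lactone acid (13-hydroxy-3-oxo-20-norgibberell-16-ene-7,19-dioic acid 19,10-lactone)
Conditions: LiCl, DMSO–H2O, 130 °C
Reagents that add atoms: none
Why: Krapcho demethoxycarbonylation removes the activating ester from C-2 of the beta-keto ester under neutral conditions that spare the lactone.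

Step 15
Reactants: 22 3-oxo lactone acid
Product: 23 15-deoxy target (3β,13-dihydroxy-20-norgibberell-16-ene-7,19-dioic acid 19,10-lactone)
Conditions: LiBH(s-Bu)3 (3.5 equiv), THF, −78 °C; then aq. NH4Cl
Reagents that add atoms: none
Why: Ketone reduction with a bulky hydride, which should attack the C-3 ketone from the equatorial side, as it does with other 4,4-disubstituted 3-ketones, and give the axial 3β-alcohol, while the lactone is not reduced at −78 °C and the acid and hydroxyl protons only consume hydride.

Step 16
Reactants: 23 15-deoxy target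
Product: 24 15-epi target (3β,13,15α-trihydroxy-20-norgibberell-16-ene-7,19-dioic acid 19,10-lactone)
Conditions: SeO2 (0.5 equiv), t-BuOOH (3 equiv), 1,4-dioxane, 23 °C
Reagents that add atoms: tert-butyl hydroperoxide CC(C)(C)OO
Why: Selenium dioxide allylic oxidation (ene reaction then [2,3]-shift) at C-15, the only allylic CH2 of the exocyclic alkene, with oxygen delivered to the exo face of the bicyclo[3.2.1]octane on the side of C-14, which should give the 15α-alcohol.

Step 17
Reactants: 24 15-epi target
Product: 25 15-oxo lactone acid (3β,13-dihydroxy-15-oxo-20-norgibberell-16-ene-7,19-dioic acid 19,10-lactone)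
Conditions: MnO2 (20 equiv), acetone, 23 °C
Reagents that add atoms: none
Why: MnO2 oxidation of the allylic 15-alcohol to the enone, selective because the 3-OH is not allylic and the 13-OH is tertiary.

Step 18
Reactants: 25 15-oxo lactone acid
Product: 26 target gibberellin (3β,13,15β-trihydroxy-20-norgibberell-16-ene-7,19-dioic acid 19,10-lactone)
Conditions: NaBH4, CeCl3·7H2O, MeOH, −78 → 0 °C
Reagents that add atoms: none
Why: Luche 1,2-reduction in which hydride should add to the enone from the exo face on the side of C-14, away from the axial hydrogen on C-11, and give the 15β-alcohol of the target.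

**Compound list**

1 | 2-(trimethylsilyloxy)buta-1,3-diene | C=CC(=C)O[Si](C)(C)C | starting material
2 | ethyl (E)-4-oxobut-2-enoate | CCOC(=O)/C=C/C=O | starting material
3 | ethyl (1R,6R)-6-formyl-3-(trimethylsilyloxy)cyclohex-3-ene-1-carboxylate | CCOC(=O)[C@@H]1CC(O[Si](C)(C)C)=CC[C@H]1C=O | intermediate
4 | ethyl (7R,8R)-8-(1,3-dioxolan-2-yl)-1,4-dioxaspiro[4.5]decane-7-carboxylate | CCOC(=O)[C@@H]1CC2(OCCO2)CC[C@H]1C1OCCO1 | intermediate
5 | 3-bromoprop-1-yne | C#CCBr | starting material
6 | ethyl (7S,8R)-8-(1,3-dioxolan-2-yl)-7-(prop-2-yn-1-yl)-1,4-dioxaspiro[4.5]decane-7-carboxylate | CCOC(=O)[C@@]1(CC#C)CC2(OCCO2)CC[C@H]1C1OCCO1 | intermediate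
7 | ethyl (1S,2R)-2-(1,3-dioxolan-2-yl)-5-oxo-1-(prop-2-yn-1-yl)cyclohexane-1-carboxylate | CCOC(=O)[C@@]1(CC#C)CC(=O)CC[C@H]1C1OCCO1 | intermediate
8 | ethyl 2-(1,3-dioxolan-2-yl)-5-hydroxy-6-methylenebicyclo[3.2.1]octane-1-carboxylate (C-2 substituent trans to the two-carbon bridge) | C=C1C[C@]2(C(=O)OCC)C[C@@]1(O)CC[C@H]2C1OCCO1 | intermediate
9 | chloroiodomethane | ClCI | starting material
10 | 2-chloro-1-[2-(1,3-dioxolan-2-yl)-5-hydroxy-6-methylenebicyclo[3.2.1]octan-1-yl]ethan-1-one | C=C1C[C@]2(C(=O)CCl)C[C@@]1(O)CC[C@H]2C1OCCO1 | intermediate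
11 | dimethyl 2-methylmalonate | COC(=O)C(C)C(=O)OC | starting material
12 | dimethyl 2-{2-[2-(1,3-dioxolan-2-yl)-5-hydroxy-6-methylenebicyclo[3.2.1]octan-1-yl]-2-oxoethyl}-2-methylmalonate | C=C1C[C@]2(C(=O)CC(C)(C(=O)OC)C(=O)OC)C[C@@]1(O)CC[C@H]2C1OCCO1 | intermediate
13 | dimethyl 2-[2-(2-formyl-5-hydroxy-6-methylenebicyclo[3.2.1]octan-1-yl)-2-oxoethyl]-2-methylmalonate | C=C1C[C@]2(C(=O)CC(C)(C(=O)OC)C(=O)OC)C[C@@]1(O)CC[C@H]2C=O | intermediate
14 | methyl acrylate | C=CC(=O)OC | starting material
15 | dimethyl 2-{2-[5-hydroxy-2-(4-methoxy-4-oxobutanoyl)-6-methylenebicyclo[3.2.1]octan-1-yl]-2-oxoethyl}-2-methylmalonate | C=C1C[C@]2(C(=O)CC(C)(C(=O)OC)C(=O)OC)C[C@@]1(O)CC[C@H]2C(=O)CCC(=O)OC | intermediate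
16 | aldol lactone: rings B, C and D with the 19,10-lactone, CO2Me and CH3 on C-4, CH2CH2CO2Me on C-10, C-6 ketone | C=C1C[C@]23C[C@@]1(O)CC[C@H]2[C@@]1(CCC(=O)OC)OC(=O)[C@](C)(C(=O)OC)[C@H]1C3=O | intermediate
17 | pentacyclic beta-keto ester: gibberellin skeleton without C-7, 19,10-lactone, 13-OH, 16-ene, ketones at C-3 and C-6, CO2Me on C-2 (C-2 not defined, keto/enol) | C=C1C[C@]23C[C@@]1(O)CC[C@H]2[C@@]12CC(C(=O)OC)C(=O)[C@@](C)(C(=O)O1)[C@H]2C3=O | intermediate
18 | (methoxymethyl)triphenylphosphonium chloride | COC[P+](c1ccccc1)(c1ccccc1)c1ccccc1.[Cl-] | starting material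
19 | C-6 methoxymethylene derivative of 17 (enol ether at C-6/C-7, E/Z not defined) | C=C1C[C@]23C[C@@]1(O)CC[C@H]2[C@@]12CC(C(=O)OC)C(=O)[C@@](C)(C(=O)O1)[C@H]2C3=COC | intermediate
20 | 2-methoxycarbonyl-3-oxo lactone 7-aldehyde (6β-CHO; 13-OH, 16-ene, 19,10-lactone) | C=C1C[C@]23C[C@@]1(O)CC[C@H]2[C@@]12CC(C(=O)OC)C(=O)[C@@](C)(C(=O)O1)[C@H]2[C@@H]3C=O | intermediate
21 | 2-methoxycarbonyl-3-oxo lactone 7-oic acid (13-OH, 16-ene, 19,10-lactone) | C=C1C[C@]23C[C@@]1(O)CC[C@H]2[C@@]12CC(C(=O)OC)C(=O)[C@@](C)(C(=O)O1)[C@H]2[C@@H]3C(=O)O | intermediate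
22 | 3-oxo lactone acid: 13-hydroxy-3-oxo-20-norgibberell-16-ene-7,19-dioic acid 19,10-lactone | C=C1C[C@]23C[C@@]1(O)CC[C@H]2[C@@]12CCC(=O)[C@@](C)(C(=O)O1)[C@H]2[C@@H]3C(=O)O | intermediate
23 | 15-deoxy target: 3β,13-dihydroxy-20-norgibberell-16-ene-7,19-dioic acid 19,10-lactone | C=C1C[C@]23C[C@@]1(O)CC[C@H]2[C@@]12CC[C@H](O)[C@@](C)(C(=O)O1)[C@H]2[C@@H]3C(=O)O | intermediate
24 | 15-epi target: 3β,13,15α-trihydroxy-20-norgibberell-16-ene-7,19-dioic acid 19,10-lactone | C=C1[C@H](O)[C@]23C[C@@]1(O)CC[C@H]2[C@@]12CC[C@H](O)[C@@](C)(C(=O)O1)[C@H]2[C@@H]3C(=O)O | intermediate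
25 | 15-oxo lactone acid: 3β,13-dihydroxy-15-oxo-20-norgibberell-16-ene-7,19-dioic acid 19,10-lactone | C=C1C(=O)[C@]23C[C@@]1(O)CC[C@H]2[C@@]12CC[C@H](O)[C@@](C)(C(=O)O1)[C@H]2[C@@H]3C(=O)O | intermediate
26 | target gibberellin: 3β,13,15β-trihydroxy-20-norgibberell-16-ene-7,19-dioic acid 19,10-lactone | C=C1[C@@H](O)[C@]23C[C@@]1(O)CC[C@H]2[C@@]12CC[C@H](O)[C@@](C)(C(=O)O1)[C@H]2[C@@H]3C(=O)O | target

**Step count and risks**

Total step count: 18. Longest linear sequence: 18 steps (from 1 and 2 to 26).

The three steps most likely to fail: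

Step 10. What may go wrong is the other pairing, in which the C-1 enolate adds to the C-6 ketone and either opens an isomeric lactonisation/Dieckmann manifold or condenses to a cyclopentenone. Epimerisation at C-9, or beta-elimination of the lactone carboxylate before ring A has closed, may also intervene. The fallback releases the C-5 enolate regiospecifically instead of relying on equilibrating enolates. It sets out from 12, whose only ketone is the C-6 ketone. Treatment with LiN(SiMe3)2 and acetic anhydride in THF at −78 °C gives the enol acetate 13-acetate F1. Acetal exchange (TsOH·H2O, acetone–H2O) gives the aldehyde F2, and the Stetter reaction of step 9 gives the keto ester F3. NaOMe (excess) in THF at −40 → 23 °C then cleaves the enol acetate, which sets the C-5 enolate free before any other enolate exists, so that aldol addition, lactonisation and Dieckmann closure follow, and the excess methoxide removes the 13-acetate. The fallback comes back to the route at 17.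

Step 11. What may go wrong is that the ylide fails to add to the hindered C-6 carbonyl, which lies between quaternary C-8 and C-5, or only enolises it. The fallback uses a smaller one-carbon nucleophile and a rearrangement. It sets out from 17. Corey–Chaykovsky epoxidation with dimethylsulfonium methylide (Me3SI, KN(SiMe3)2, THF–DMSO, 0 °C) gives the spiro-epoxide F4. Meinwald rearrangement (BF3·OEt2, CH2Cl2, −78 °C) with hydride shift gives the C-7 aldehyde, which is equilibrated at C-6 as in step 12. The fallback comes back to the route at 20.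

Step 9. What may go wrong is epimerisation at C-9 and intramolecular aldol reaction of the keto aldehyde under the basic carbene conditions, or slow acyl anion formation at the hindered aldehyde. The fallback builds the ketone by acyl substitution under neutral conditions. It sets out from 13. Pinnick oxidation (NaClO2, NaH2PO4, 2-methylbut-2-ene) gives the acid F5. Thioesterification (EtSH, DCC, DMAP, CH2Cl2) gives the S-ethyl thioester F6. Fukuyama coupling with IZnCH2CH2CO2Me and PdCl2(PPh3)2 (5 mol%) in toluene–THF at 23 °C gives the gamma-keto ester. The fallback comes back to the route at 15.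

Further compounds

F1 | step 10 | enol acetate 13-acetate of 12 (C-5/C-6 enol acetate, 13-acetate, C-10 dioxolane; enol geometry not defined) | C=C1C[C@]2(C(OC(C)=O)=CC(C)(C(=O)OC)C(=O)OC)C[C@@]1(OC(C)=O)CC[C@H]2C1OCCO1
F2 | step 10 | C-10 aldehyde of F1 | C=C1C[C@]2(C(OC(C)=O)=CC(C)(C(=O)OC)C(=O)OC)C[C@@]1(OC(C)=O)CC[C@H]2C=O
F3 | step 10 | gamma-keto ester of F2 (C-10 ketone with CH2CH2CO2Me) | C=C1C[C@]2(C(OC(C)=O)=CC(C)(C(=O)OC)C(=O)OC)C[C@@]1(OC(C)=O)CC[C@H]2C(=O)CCC(=O)OC
F4 | step 11 | spiro-epoxide of 17 at C-6 (C-6 configuration not defined) | C=C1C[C@]23C[C@@]1(O)CC[C@H]2[C@@]12CC(C(=O)OC)C(=O)[C@@](C)(C(=O)O1)[C@H]2C34CO4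
F5 | step 9 | C-10 carboxylic acid from 13 | C=C1C[C@]2(C(=O)CC(C)(C(=O)OC)C(=O)OC)C[C@@]1(O)CC[C@H]2C(=O)O
F6 | step 9 | S-ethyl thioester of F5 | C=C1C[C@]2(C(=O)CC(C)(C(=O)OC)C(=O)OC)C[C@@]1(O)CC[C@H]2C(=O)SCC
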